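The earlier runs and the new flask are simulated for substances that don't exist.

Carry one number through these flasks: the chance that a lost Q ends as G.

| flask | Q | Z | temperature | remark | time |
|---|---|---|---|---|---|
| north-east | 0.20 M | 0.040 M | −5 °C | run made earlier |  |
| east | 0.80 M | 0.040 M | 17 °C | run made earlier |  |
| south-west | 0.40 M | 0.080 M | −5 °C | run made earlier |  |
| cedar | 0.40 M | 0.0400 M | 5 °C |  | 5.0 min |
| alder | 0.40 M | 0.0400 M | −15 °C |  | 5.0 min |
| elm | 0.40 M | 0.0400 M | 25 °C |  | 5.0 min |

- north-east (time / min: G / %, Q / %): 0.333: 0, 100; 1.00: 4, 94; 1.50: 4, 94; 2.50: 7, 90; 4.00: 9, 79; 5.00: 11, 78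
- east (time / s: G / %, Q / %): 10.0: 7, 83; 20.0: 17, 67; 30.0: 20, 60; 50.0: 28, 43; 80.0: 40, 33; 90.0: 41, 30
- south-west (time / min: G / %, Q / %): 0.417: 2, 96; 0.667: 6, 96; 1.33: 0, 90; 2.50: 4, 81; 5.00: 14, 70

(readings scatter by 2 percentage points)



- which flask leads in amount of G, in percent of the Q charged ("all alike" within 1.5 percentage points) (cedar / alder / elm / all alike)
- how much G is there at the end, in percent of the Q charged: cedar
- how much G is there at the end, in percent of the Q charged: alder
- how much G is there at the end, in percent of the Q charged: elm

Where does a lost Q go? Part of it turns up as G. East ends at 90.0 s with 30% Q and 41% G, which gives 0.586. That is the fork share, the selectivity: G found per Q lost.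

Why read it in east? East lost more Q than either cold run, so the scatter weighs least there.

And the cold runs? North-east reads 0.500 and south-west 0.467, both lower than east.

So is the share constant? That is unproven. Their losses are smaller, so the same scatter of 2 percentage points weighs more on their shares.

How much Q does cedar lose? Treat the fall as one exponent over 5.0 min. North-east reaches 0.248. East, scaled to that time, reaches 4.01. Cedar's charge of Q lies midway by ratio between theirs, and 5 °C lies near the middle of −5 °C and 17 °C. Their geometric mean is 0.999, so conversion is 63.2%.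

And G? Share times conversion gives 37.0% for cedar.

The forecast names elm as leader. It gives cedar 31% (23% to 38%), alder 5% (2% to 10%) and elm 50% (40% to 62%). On the share it says “so I take about 0.55”. My cedar figure is higher than its 31%.

The flasks give 34.9% in cedar, 2.52% in alder and 54.8% in elm, so elm leads.

    Q ⇌ G + J (K = 0.750 M, k = 0.0260 s⁻¹, Ea = 91.0 kJ mol⁻¹, ΔH = −35.0 kJ mol⁻¹)
    2 Q → X (k = 0.0117 L mol⁻¹ s⁻¹, Ea = 65.0 kJ mol⁻¹)
    Q + Z → L (k = 0.0902 L mol⁻¹ s⁻¹, Ea = 65.0 kJ mol⁻¹)
    (constants at 25 °C)

The fork share times conversion gives elm 49.6% against 54.8%. The flask like elm kept at 0 °C lost 41.2% of its Q, so the share gives 24.2%, and that flask holds 20.7%. Alder gives 5.02% against 2.52%. What the temperature does to the making of G + J opens the gap between elm and alder: that gap is 52 points in the flasks as they ran, and with this effect taken away it is −1.4 points.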